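**Retrosynthetic overview**

1. Rings A and B are bought, not built: ring A arrives as acetophenone 1 and takes its prenyl group from bromide 2 by direct C-alkylation (giving 3); ring B arrives as isovanillin 4.
2. Cα=Cβ disconnection: aldol condensation of 3 with 4 gives the open-chain chalcone 5, the laboratory counterpart of the biosynthetic chalcone.
3. O1–C2 disconnection: a catalyst-controlled, chalcone-isomerase-type oxa-Michael closure of 5 gives (2S)-flavanone 6; ring C is the only ring formed, and it is formed last.
4. C3–O disconnection: 6 is hydroxylated at C3 in the same operation, in the manner of flavanone 3-hydroxylase, through enol ether 7 and epoxide 8 to the target 9.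

Assumption: the thiourea pseudoenantiomer is chosen to deliver (2S)-6, and its facial sense must be confirmed on the first run (the quinidine- and quinine-derived forms are equally available); acetophenone 1 is a catalogue compound.

**Route**

Step 1
Reactants: 1 1-(2,6-dihydroxy-4-methoxyphenyl)ethanone; 2 prenyl bromide (1-bromo-3-methylbut-2-ene)
Product: 3 1-[2,6-dihydroxy-4-methoxy-3-(3-methylbut-2-en-1-yl)phenyl]ethanone
Conditions: 2 (0.9 equiv), 10% aq. KOH, 0 °C → rt, 3 h; then dilute HCl; unreacted 1 recovered and recycled
Reagents that add atoms: none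
Why: C-alkylation of the ambident phloroglucinol-type phenoxide (water solvates the oxygens and steers the soft allylic bromide to carbon), a prenyltransferase-like step; the two open ring positions of 1 are equivalent by symmetry, so only one mono-C-prenyl isomer can form, and no stereocentre is created.

Step 2
Reactants: 3 1-[2,6-dihydroxy-4-methoxy-3-(3-methylbut-2-en-1-yl)phenyl]ethanone; 4 isovanillin (3-hydroxy-4-methoxybenzaldehyde)
Product: 5 (E)-1-[2,6-dihydroxy-4-methoxy-3-(3-methylbut-2-en-1-yl)phenyl]-3-(3-hydroxy-4-methoxyphenyl)prop-2-en-1-one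
Conditions: LiN(SiMe3)2 (4.6 equiv), THF, −78 °C → rt; cold dilute aq. HCl to pH 3, fast extraction, acid-washed silica
Reagents that add atoms: none
Why: Claisen–Schmidt aldol condensation through the lithium polyanion: the lithium phenoxides mask all three OH groups in the flask, the lithium enolate adds to the aldehyde (its meta-phenoxide cannot deactivate the CHO by resonance), and E1cB loss of hydroxide gives the E-enone, while the cold acidic work-up keeps the 2',6'-dihydroxychalcone from closing prematurely.

Step 3
Reactants: 5 (E)-1-[2,6-dihydroxy-4-methoxy-3-(3-methylbut-2-en-1-yl)phenyl]-3-(3-hydroxy-4-methoxyphenyl)prop-2-en-1-one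
Product: 9 (2R,3R)-3,5-dihydroxy-2-(3-hydroxy-4-methoxyphenyl)-7-methoxy-6-(3-methylbut-2-en-1-yl)-2,3-dihydro-4H-chromen-4-one, via (2S)-flavanone 6 (not isolated), via tris(trimethylsilyl) enol ether 7 (not isolated), via silyloxy epoxide 8 (not isolated)
Conditions: (a) 1-[3,5-bis(trifluoromethyl)phenyl]-3-(6'-methoxycinchonan-9-yl)thiourea (10 mol %, the 9-epi-quinidine or 9-epi-quinine pseudoenantiomer, whichever gives the (2S)-flavanone), toluene/CH2Cl2, −40 °C; (b) Et3N (5 equiv), Me3SiOTf (4 equiv), −78 → −20 °C, then evaporate, pentane, filter under Ar; (c) dimethyldioxirane (1.0 equiv), acetone/CH2Cl2, −78 °C; (d) aq. citric acid, MeOH/THF, 0 °C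
Reagents that add atoms: dimethyldioxirane, CC1(C)OO1 (oxygen of the 3-OH); trimethylsilyl trifluoromethanesulfonate, C[Si](C)(C)OS(=O)(=O)C(F)(F)F (Me3Si groups of 7 and 8 only, lost again before 9)
Why: Proposed new method: a catalyst-controlled, chalcone-isomerase-type 6-endo oxa-Michael cyclisation of the free, unactivated 2',6'-dihydroxychalcone, in which the quinuclidine nitrogen deprotonates the unhindered 6'-OH while the thiourea N–H bonds hold the carbonyl that the prenyl-buttressed 2'-OH already chelates, so that the phenoxide is delivered to one face of Cβ (setting C2 as S) and the ring closes through the oxygen remote from the prenyl group (6-prenyl, not 8-prenyl); the closest known reaction type is the cinchona-thiourea-catalysed oxa-Michael cyclisation of ester-activated 2'-hydroxychalcones to flavanones, and the reactivity relied on is that of 6'-hydroxychalcones, which close spontaneously near neutral pH; the flavanone is then oxidised in the flask by a Rubottom oxidation, where soft enolisation (no strong base, hence no retro-oxa-Michael racemisation at C2) gives 7, dimethyldioxirane epoxidises the enol ether on the face anti to the C2 aryl group to set C3 trans (3R), and mild acid unmasks the α-hydroxy ketone and the phenols.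

**Compound list**

1 | 1-(2,6-dihydroxy-4-methoxyphenyl)ethanone | CC(=O)c1c(O)cc(OC)cc1O | starting material
2 | prenyl bromide (1-bromo-3-methylbut-2-ene) | CC(C)=CCBr | starting material
3 | 1-[2,6-dihydroxy-4-methoxy-3-(3-methylbut-2-en-1-yl)phenyl]ethanone | CC(=O)c1c(O)cc(OC)c(CC=C(C)C)c1O | intermediate
4 | isovanillin (3-hydroxy-4-methoxybenzaldehyde) | COc1ccc(C=O)cc1O | starting material
5 | (E)-1-[2,6-dihydroxy-4-methoxy-3-(3-methylbut-2-en-1-yl)phenyl]-3-(3-hydroxy-4-methoxyphenyl)prop-2-en-1-one | COc1ccc(/C=C/C(=O)c2c(O)cc(OC)c(CC=C(C)C)c2O)cc1O | intermediate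
6 | (2S)-5-hydroxy-2-(3-hydroxy-4-methoxyphenyl)-7-methoxy-6-(3-methylbut-2-en-1-yl)-2,3-dihydro-4H-chromen-4-one | COc1ccc([C@H]2Oc3cc(OC)c(CC=C(C)C)c(O)c3C(=O)C2)cc1O | intermediate (not isolated)
7 | (2S)-7-methoxy-2-[4-methoxy-3-(trimethylsilyloxy)phenyl]-6-(3-methylbut-2-en-1-yl)-4,5-bis(trimethylsilyloxy)-2H-chromene | COc1ccc([C@H]2Oc3cc(OC)c(CC=C(C)C)c(O[Si](C)(C)C)c3C(O[Si](C)(C)C)=C2)cc1O[Si](C)(C)C | intermediate (not isolated)
8 | 3,4-epoxide of 7 (2R,3R,4R in flavan numbering): oxirane oxygen on the ring face opposite the C2 aryl group, 4-OSiMe3 and both aryl OSiMe3 groups retained | COc1ccc([C@H]2Oc3cc(OC)c(CC=C(C)C)c(O[Si](C)(C)C)c3[C@]4(O[Si](C)(C)C)O[C@@H]42)cc1O[Si](C)(C)C | intermediate (not isolated)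
9 | (2R,3R)-3,5-dihydroxy-2-(3-hydroxy-4-methoxyphenyl)-7-methoxy-6-(3-methylbut-2-en-1-yl)-2,3-dihydro-4H-chromen-4-one | COc1ccc([C@H]2Oc3cc(OC)c(CC=C(C)C)c(O)c3C(=O)[C@@H]2O)cc1O | target

**Step count and risks**

Total step count: 3 (step 3 is one telescoped operation without purification of 6, 7 or 8). Longest linear sequence: 3 (1 → 3 → 5 → 9).

Steps most likely to fail, most risky first:

Step 3. Three things can go wrong:
- the enantioselectivity on an unactivated chalcone may be only moderate;
- closure through the prenyl-flanked oxygen would give the 8-prenyl isomer;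
- dimethyldioxirane may touch the prenyl double bond if more than one equivalent is present.

Fallback (sets out from 5, comes back at 6): give up catalyst control in favour of thermodynamic closure plus resolution with recycling. Heating 5 with NaOAc in EtOH gives the racemic 6-prenylflavanone, that is 6 together with its mirror image (2R)-6-prenylflavanone F1, next to the 8-prenyl regioisomer as its two enantiomers (2S)-8-prenylflavanone F2 and (2R)-8-prenylflavanone F3. Silica chromatography separates the regioisomers; F2 and F3 go back into the same NaOAc/EtOH conditions, where they reopen to 5 and redistribute. The 6/F1 racemate is resolved by preparative chromatography on an amylose tris(3,5-dimethylphenylcarbamate) phase, and F1 is racemised through 5 under the same basic conditions and recycled. Pure 6 then re-enters step 3 at stage (b).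

Step 1. Direct C-prenylation competes with O-prenylation and double C-prenylation, and yields of such reactions are usually modest. Fallback (sets out from 1, comes back at 3): move the prenyl group onto carbon by sigmatropic rearrangement. Alkylation of 1 with 2 and K2CO3 in acetone stops cleanly at the mono-ether, because the second OH stays chelated, giving the aryl prenyl ether 1-[2-hydroxy-4-methoxy-6-(3-methylbut-2-en-1-yloxy)phenyl]ethanone F4. Heating F4 in N,N-diethylaniline at about 200 °C triggers ortho-Claisen rearrangement followed by Cope shift (para-Claisen), which places an unrearranged prenyl group para to the former ether oxygen. By the symmetry of the ring that position is the one required, so the product is 3.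

Step 2. The lithium polyanion may be sluggish or poorly soluble, and 5 may close to racemic flavanone during work-up. Fallback (sets out from 3 and 4, comes back at 5): mask the non-chelated phenols and run a simple dianion aldol.
- t-BuMe2SiCl and imidazole convert 3 into the mono-silyl ether 1-[6-(tert-butyldimethylsilyloxy)-2-hydroxy-4-methoxy-3-(3-methylbut-2-en-1-yl)phenyl]ethanone F5 (the less hindered OH reacts, the other stays chelated).
- The same reagents convert 4 into 3-(tert-butyldimethylsilyloxy)-4-methoxybenzaldehyde F6.
- LiN(SiMe3)2 (2.2 equiv) in THF condenses F5 with F6 to the bis-silyl chalcone F7, quenched with dilute HCl.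
- Bu4NF buffered with AcOH in THF at 0 °C removes both silyl groups without base-induced ring closure and gives 5.

**Further compounds**

F1 | step 3 | (2R)-5-hydroxy-2-(3-hydroxy-4-methoxyphenyl)-7-methoxy-6-(3-methylbut-2-en-1-yl)-2,3-dihydro-4H-chromen-4-one (enantiomer of 6) | COc1ccc([C@@H]2Oc3cc(OC)c(CC=C(C)C)c(O)c3C(=O)C2)cc1O
F2 | step 3 | (2S)-5-hydroxy-2-(3-hydroxy-4-methoxyphenyl)-7-methoxy-8-(3-methylbut-2-en-1-yl)-2,3-dihydro-4H-chromen-4-one | COc1ccc([C@H]2Oc3c(CC=C(C)C)c(OC)cc(O)c3C(=O)C2)cc1O
F3 | step 3 | (2R)-5-hydroxy-2-(3-hydroxy-4-methoxyphenyl)-7-methoxy-8-(3-methylbut-2-en-1-yl)-2,3-dihydro-4H-chromen-4-one | COc1ccc([C@@H]2Oc3c(CC=C(C)C)c(OC)cc(O)c3C(=O)C2)cc1O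
F4 | step 1 | 1-[2-hydroxy-4-methoxy-6-(3-methylbut-2-en-1-yloxy)phenyl]ethanone | CC(=O)c1c(O)cc(OC)cc1OCC=C(C)C
F5 | step 2 | 1-[6-(tert-butyldimethylsilyloxy)-2-hydroxy-4-methoxy-3-(3-methylbut-2-en-1-yl)phenyl]ethanone | CC(=O)c1c(O[Si](C)(C)C(C)(C)C)cc(OC)c(CC=C(C)C)c1O
F6 | step 2 | 3-(tert-butyldimethylsilyloxy)-4-methoxybenzaldehyde | COc1ccc(C=O)cc1O[Si](C)(C)C(C)(C)C
F7 | step 2 | (E)-1-[6-(tert-butyldimethylsilyloxy)-2-hydroxy-4-methoxy-3-(3-methylbut-2-en-1-yl)phenyl]-3-[3-(tert-butyldimethylsilyloxy)-4-methoxyphenyl]prop-2-en-1-one | COc1ccc(/C=C/C(=O)c2c(O[Si](C)(C)C(C)(C)C)cc(OC)c(CC=C(C)C)c2O)cc1O[Si](C)(C)C(C)(C)C
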